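The pitfall is to set the two product-forming constants side by side, 390 L mol⁻¹ s⁻¹ against 0.23 L mol⁻¹ s⁻¹, and conclude that target must swamp the isomer of the product.

    substrate ⇌ tautomer (K1 = 1.3, k1 = 0.0025 s⁻¹, Ea1 = 76.0 kJ mol⁻¹, ΔH1 = −11.0 kJ mol⁻¹)
    substrate + reagent → isomer of the product (k2 = 0.23 L mol⁻¹ s⁻¹, Ea2 = 35.0 kJ mol⁻¹)
    reagent + tautomer → target (k3 = 390 L mol⁻¹ s⁻¹, Ea3 = 37.0 kJ mol⁻¹)
    reagent ⇌ dormant form (K4 = 1.4, k4 = 0.0011 s⁻¹, Ea4 = 79.0 kJ mol⁻¹, ΔH4 = −15.0 kJ mol⁻¹)
    tautomer → side product (k5 = 0.0083 s⁻¹, Ea5 = 64.0 kJ mol⁻¹)
    (constants at −20 °C)

| flask | substrate | reagent | temperature | time | remark |
|---|---|---|---|---|---|
| Tuesday's | 0.050 M | 0.0500 M (fed, over 6.0 min) | −20 °C | 15 min | all else is in the flask from the start; the feed brings no volume worth counting |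
| Friday's | 0.050 M (fed, over 6.0 min) | 0.0500 M |  | 15 min | the addition at −60 °C, then warmed to −20 °C; the feed brings no volume worth counting |
| Monday's | 0.050 M (fed, over 40 s) | 0.0500 M | −20 °C | 15 min | all else is in the flask from the start; the feed brings no volume worth counting |
| Sunday's | 0.050 M | 0.0500 M | −20 °C | 15 min | everything together at the start |

1. which flask leads in amount of isomer of the product, in percent of the substrate charged ("all alike" within 1.5 percentage points) (Tuesday's / Friday's / Monday's / Sunday's / all alike)
2. how much isomer of the product is there at the end, in percent of the substrate charged: Tuesday's
3. how much isomer of the product is there at the end, in percent of the substrate charged: Friday's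
4. how much isomer of the product is there at the end, in percent of the substrate charged: Monday's
5. how much isomer of the product is there at the end, in percent of the substrate charged: Sunday's

- constants are those at −20 °C; use the activation energies and enthalpies for any other temperature

Those two steps start from different species, so they are not the race you should look at. At the charged reagent level, tautomer meets reagent far faster than it turns into side product, so nearly all of it becomes target. The race stands one step earlier, where substrate either meets reagent directly or tautomerises. Fold that into the branching number S, a selectivity factor: the direct constant times the reagent concentration, over the forward tautomerisation constant. At the charge, 4.60, which is also the ratio of the half-lives 4.6 min and 1.0 min. It says how many substrate molecules go direct for each one that tautomerises, so the direct share at any moment is S/(1 + S).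

In Sunday's flask each route spends one reagent per substrate and the charges are equal, so with the dormant form set aside S falls in step with the substrate. Summing the shares gives 1 − ln(1 + S)/S, which I reckon as 62.5%. For Monday's I keep that figure, since 40 s is shorter than the tautomerisation half-life. I hold it a little high, because the reagent's forward half-life towards the dormant form, 11 min, is shorter than the run.

One number is not enough for the other two flasks. In Tuesday's flask the feed supplies 1.11 times what tautomerisation of the charged substrate takes. If reagent is used about as it comes, the surplus, 0.111, is the running S that the feed holds while substrate stands near its charge. The direct share for that stretch is 10.0%. My reckoning stops there, with that early S far lower than the 4.60 of Sunday's charge, so I place Tuesday's below Sunday's, without a figure. For Friday's, the direct barrier is lower than the tautomerisation barrier, so the cold addition raises S and I place that flask above Sunday's, without a figure.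

The forecast names Friday's, with 27% for Tuesday's, on the ground that “slow reagent feed starves it”, 59% for Friday's, 57% for Monday's and 57% for Sunday's. My 62.5% for Sunday's is higher than the forecast's figure for that flask. The simulation gives 25.8%, 58.8%, 55.7% and 56.9% in that order, so Friday's leads.

Sunday's flask ends 5.6 percentage points below my 62.5%. Now take Tuesday's flask with 0.085 M of reagent, fed over the same 6.0 min. Its charge number is 7.82, and the running S that its feed holds while substrate stands near its charge is 0.889, against 0.111 in Tuesday's itself; that gives a direct share of 47.1% for that early stretch. At the end, that neighbour holds 52.0% isomer of the product.

The constants were chosen freely; the result is computed.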